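Phenanthrene numbering is used: ring A = C1–C4, C4a, C10a; ring B = C4a, C4b, C8a, C9, C10, C10a; ring C = C4b, C5–C8, C8a. The retrosynthesis cuts, in order, the O–benzyl bond at C1, C8a–C9 (ring B), the aminal C–O, aminal C–N and C6–N bonds (oxazolidine, pyrrolidine), C5–O (dearomatised ring C), C8a–Br, and C4a–C4b (biaryl).
Forward: a ring A acetophenone boronate and a ring C bromophenol are made separately and joined at C4a–C4b. C8a is brominated, and ring C is dearomatised to the C8 dienone carrying C5–OH. 4,4-Diethoxybutylamine enters at C6 and closes the pyrrolidine and the oxazolidine. Ring B closes last, and debenzylation ends the route.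
Enabling feature: the C10 ketone of ring B and the C8 ketone of ring C are 1,4-related through C9–C8a, so both ends of the bond to be made are ketone α-carbons. The C8a–Br bond lets zerovalent palladium invert the polarity of C8a. The acetyl CH3 (C9) is the only enolisable position.
Stereochemistry: bromination at C8a locks the C4a–C4b axis, and a cinchona urea catalyst should set it as aR by dynamic kinetic resolution. The acetyl group held over one face of ring C sends singlet oxygen to the other face, which turns the axis into 5R. The aminal carbon (S) follows C5 under thermodynamic control, and the axis vanishes when ring B forms.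

Key step: step 13

Remark: the product of the key step and the target are written, like the target SMILES, in the C10 keto / C9 methylene form; the C10 enol (ring B as a 1-naphthol) is a prototropic tautomer of the same compound and changes nothing in the route.
Remark: SMILES cannot encode the C4a–C4b axis, so its sense is given in the compound names.

Step 1
Reactants: 1 1-bromo-3,5-dimethoxybenzene; 2 acetyl chloride
Product: 3 1-(2-bromo-4,6-dimethoxyphenyl)ethan-1-one
Conditions: AlCl3 (1.2 equiv), CH2Cl2, 0 °C
Reagents that add atoms: none
Why: Friedel–Crafts acylation takes the position ortho to bromine and para to a methoxy group, because the only other activated site lies between two methoxy groups and is more crowded, and this places the future C10–C9 acetyl unit next to the future C4a.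

Step 2
Reactants: 3 1-(2-bromo-4,6-dimethoxyphenyl)ethan-1-one
Product: 4 1-(2-bromo-6-hydroxy-4-methoxyphenyl)ethan-1-one
Conditions: BCl3 (1.1 equiv), CH2Cl2, −78 to 0 °C; H2O
Reagents that add atoms: none
Why: In this chelation-controlled Lewis acid ether cleavage, boron binds the acetyl oxygen and the ortho methoxy oxygen in a six-membered chelate, so only that methyl ether (future C1–O) is cut and the para one survives.

Step 3
Reactants: 4 1-(2-bromo-6-hydroxy-4-methoxyphenyl)ethan-1-one
Product: 5 1-[2-(benzyloxy)-6-bromo-4-methoxyphenyl]ethan-1-one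
Conditions: BnBr, K2CO3, DMF, 50 °C
Reagents that add atoms: benzyl bromide, BrCc1ccccc1
Why: Williamson ether synthesis on the acidic hydrogen-bonded phenol masks C1–OH with a group that withstands base, acid, oxidants and palladium coupling and leaves by hydrogenolysis.

Step 4
Reactants: 5 1-[2-(benzyloxy)-6-bromo-4-methoxyphenyl]ethan-1-one
Product: 6 1-[2-(benzyloxy)-4-methoxy-6-(4,4,5,5-tetramethyl-1,3,2-dioxaborolan-2-yl)phenyl]ethan-1-one
Conditions: B2pin2, PdCl2(dppf) (3 mol %), KOAc, 1,4-dioxane, 90 °C
Reagents that add atoms: bis(pinacolato)diboron, CC1(C)OB(OC1(C)C)B1OC(C)(C)C(C)(C)O1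
Why: In this Miyaura borylation the ortho acetyl group speeds oxidative addition, and the weak acetate base leaves the methyl ketone unenolised.

Step 5
Reactants: 7 2,3-dimethoxytoluene
Product: 8 1-bromo-3,4-dimethoxy-2-methylbenzene
Conditions: NBS, MeCN, 0 °C to rt
Reagents that add atoms: N-bromosuccinimide, O=C1CCC(=O)N1Br
Why: In this electrophilic aromatic bromination only the methoxy group remote from the methyl group can lie in the ring plane, so it directs bromine to its para position next to the methyl group, which is the future C4b.

Step 6
Reactants: 8 1-bromo-3,4-dimethoxy-2-methylbenzene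
Product: 9 5-bromo-2,3-dimethoxy-4-methylbenzaldehyde
Conditions: Cl2CHOMe, TiCl4, CH2Cl2, −10 to 0 °C; H2O
Reagents that add atoms: dichloromethyl methyl ether, COC(Cl)Cl; water, O
Why: Rieche formylation goes ortho to the in-plane methoxy group and para to the methyl group (future C8), since this is the most electron-rich site left and titanium coordination to that methoxy oxygen favours it over the position next to bromine.

Step 7
Reactants: 9 5-bromo-2,3-dimethoxy-4-methylbenzaldehyde
Product: 11 5-bromo-2,3-dimethoxy-4-methylphenol, via aryl formate 10 (not isolated)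
Conditions: mCPBA, CH2Cl2, rt; NaHCO3 wash; then K2CO3 (0.2 equiv), MeOH, rt
Reagents that add atoms: 3-chloroperoxybenzoic acid, OOC(=O)c1cccc(Cl)c1
Why: Baeyer–Villiger oxidation of an electron-rich benzaldehyde proceeds by aryl migration, and methanolysis of the formate then unmasks the C8 phenol without touching the aryl bromide.

Step 8
Reactants: 6 1-[2-(benzyloxy)-4-methoxy-6-(4,4,5,5-tetramethyl-1,3,2-dioxaborolan-2-yl)phenyl]ethan-1-one; 11 5-bromo-2,3-dimethoxy-4-methylphenol
Product: 12 1-[3-(benzyloxy)-5'-hydroxy-3',4',5-trimethoxy-2'-methylbiphenyl-2-yl]ethan-1-one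
Conditions: Pd(OAc)2 (3 mol %), 2-dicyclohexylphosphino-2',6'-dimethoxybiphenyl (6 mol %), K3PO4, 1,4-dioxane/H2O, 80 °C
Reagents that add atoms: none
Why: Suzuki–Miyaura coupling forms C4a–C4b with only two of the four ortho positions occupied, which a bulky biarylphosphine handles, and the free phenol and the ketone tolerate aqueous phosphate.

Step 9
Reactants: 12 1-[3-(benzyloxy)-5'-hydroxy-3',4',5-trimethoxy-2'-methylbiphenyl-2-yl]ethan-1-one
Product: 13 (aR)-1-[3-(benzyloxy)-2'-bromo-3'-hydroxy-4',5,5'-trimethoxy-6'-methylbiphenyl-2-yl]ethan-1-one
Conditions: N-bromoacetamide (1.0 equiv, slow addition), 9-epi-quinine- or 9-epi-quinidine-derived 1-[3,5-bis(trifluoromethyl)phenyl]-3-(6'-methoxycinchonan-9-yl)urea (10 mol %, the one that gives 13 being chosen by trial), toluene, 0 °C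
Reagents that add atoms: N-bromoacetamide, CC(=O)NBr
Why: In this organocatalytic atroposelective electrophilic bromination under dynamic kinetic resolution, the doubly ortho-substituted axis of 12 still rotates at 0 °C, the bifunctional catalyst should bind the C8 phenol (quinuclidine) and the acetyl oxygen (urea) of one helical conformer, and bromine goes to C8a, the only free position of ring C, which locks the C4a–C4b axis as aR (the route is written for the pseudoenantiomer that gives this sense).

Step 10
Reactants: 13 (aR)-1-[3-(benzyloxy)-2'-bromo-3'-hydroxy-4',5,5'-trimethoxy-6'-methylbiphenyl-2-yl]ethan-1-one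
Product: 15 (4R)-3-[2-acetyl-3-(benzyloxy)-5-methoxyphenyl]-2-bromo-4-hydroxy-5,6-dimethoxy-4-methylcyclohexa-2,5-dien-1-one (5R in phenanthrene numbering; axis aR), via hydroperoxide 14 (not isolated)
Conditions: O2, 5,10,15,20-tetraphenylporphyrin (1 mol %), white LED, CH2Cl2/MeOH, −30 °C; then PPh3
Reagents that add atoms: dioxygen, O=O
Why: Sensitised photooxygenation of a para-alkylphenol followed by phosphine reduction of the hydroperoxide bonds oxygen to C5, para to the C8 hydroxyl, and so avoids the cationic oxidations that would attack the methoxy-bearing C7; oxygen should approach the ring C face opposite to the acetyl group that the perpendicular ring A holds over C5, so the aR axis becomes 5R, and any 5S epimer is a diastereomer removable by chromatography.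

Step 11
Reactants: 15 (4R)-3-[2-acetyl-3-(benzyloxy)-5-methoxyphenyl]-2-bromo-4-hydroxy-5,6-dimethoxy-4-methylcyclohexa-2,5-dien-1-one; 16 4,4-diethoxybutan-1-amine
Product: 17 (4R)-3-[2-acetyl-3-(benzyloxy)-5-methoxyphenyl]-2-bromo-5-[(4,4-diethoxybutyl)amino]-4-hydroxy-6-methoxy-4-methylcyclohexa-2,5-dien-1-one
Conditions: EtOH, 45 °C
Reagents that add atoms: none
Why: In this addition–elimination at a vinylogous ester, C6 is the β-carbon of the C8 enone and carries the only leaving group in such a position, so the primary amine should give the vinylogous amide while the α-methoxy group at C7, the fully substituted C4b and the hindered acetyl group stay untouched.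

Step 12
Reactants: 17 (4R)-3-[2-acetyl-3-(benzyloxy)-5-methoxyphenyl]-2-bromo-5-[(4,4-diethoxybutyl)amino]-4-hydroxy-6-methoxy-4-methylcyclohexa-2,5-dien-1-one
Product: 18 C8a-bromo dienone aminal (5R; aminal carbon S): ring C dienone with C8=O, C7–OMe and C8a–Br; oxazolidine C5–O–CH–N–C6 fused to the pyrrolidine; C5–CH3; 2-acetyl-3-(benzyloxy)-5-methoxyphenyl at C4b
Conditions: CF3CO2H (0.3 equiv), 4 Å molecular sieves, CH2Cl2, 0 °C to rt
Reagents that add atoms: none
Why: In this acid-catalysed N,O-acetal formation the acetal ionises, the vinylogous amide nitrogen closes the pyrrolidine and the C5 hydroxyl traps the cyclic acyliminium-type ion to close the oxazolidine, and because this closure is reversible the aminal carbon should settle under thermodynamic control as S, with its hydrogen cis to the C5 methyl group and the pyrrolidine CH2 on the uncrowded opposite face.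

Step 13
Reactants: 18 C8a-bromo dienone aminal (5R; aminal carbon S)
Product: 19 C1 O-benzyl ether of the target (5R; aminal carbon S)
Conditions: Pd2(dba)3 (5 mol %), P(tBu)3·HBF4 (12 mol %), Cs2CO3 (3 equiv), degassed toluene, 80 °C; aqueous NH4Cl
Reagents that add atoms: none
Why: Zerovalent palladium inserts into the C8a–Br bond of the α-bromodienone and thereby turns the normally nucleophilic α-carbon of the C8 ketone into an electrophilic vinylpalladium centre; carbonate then removes a proton from the palladium-bound acetyl group, and C–C reductive elimination from the carbon-bound enolate joins C9 to C8a. The closest known reaction type is the intramolecular palladium-catalysed α-vinylation and α-arylation of ketone enolates with bulky electron-rich phosphines. Ring B closes as a six-membered carbocycle in a 6-(enolendo) sense by reductive elimination from a seven-membered palladacycle (Pd, C8a, C4b, C4a, C10a, C10, C9), so the trajectory limits of a direct displacement do not apply. No stereocentre is formed, C5 and the aminal carbon carry no acidic hydrogen and should stay untouched, and either rotamer about C4a–C4b can swing the acetyl group toward C8a, so the axis is erased here. The step needs C- rather than O-vinylation, no hydrodebromination and no 5-exo conjugate addition of the enolate to C4b; P(tBu)3 speeds C–C reductive elimination, the weak, poorly soluble base keeps free enolate low, the acetyl CH3 is the only enolisable site and C8a–Br is the only carbon–halogen bond. Extra base is supplied because 19 should be deprotonated at C9 to its naphtholate, which also shields it from further coupling until the work-up.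

Step 14
Reactants: 19 C1 O-benzyl ether of the target
Product: 20 target CNP0528850.1 (5R; aminal carbon S)
Conditions: H2 (1 atm), palladium on carbon (10 wt %), EtOAc, rt
Reagents that add atoms: none
Why: Catalytic hydrogenolysis of the primary benzyl aryl ether should be faster than reduction of the two tetrasubstituted conjugated double bonds of ring C or cleavage of the tertiary C5–O bond, and the neutral medium leaves both stereocentres alone.

Compound list
1 | 1-bromo-3,5-dimethoxybenzene | COc1cc(Br)cc(OC)c1 | starting material
2 | acetyl chloride | CC(Cl)=O | starting material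
3 | 1-(2-bromo-4,6-dimethoxyphenyl)ethan-1-one | CC(=O)c1c(Br)cc(OC)cc1OC | intermediate
4 | 1-(2-bromo-6-hydroxy-4-methoxyphenyl)ethan-1-one | CC(=O)c1c(O)cc(OC)cc1Br | intermediate
5 | 1-[2-(benzyloxy)-6-bromo-4-methoxyphenyl]ethan-1-one | CC(=O)c1c(Br)cc(OC)cc1OCc1ccccc1 | intermediate
6 | 1-[2-(benzyloxy)-4-methoxy-6-(4,4,5,5-tetramethyl-1,3,2-dioxaborolan-2-yl)phenyl]ethan-1-one | CC(=O)c1c(B2OC(C)(C)C(C)(C)O2)cc(OC)cc1OCc1ccccc1 | intermediate
7 | 2,3-dimethoxytoluene | COc1cccc(C)c1OC | starting material
8 | 1-bromo-3,4-dimethoxy-2-methylbenzene | COc1ccc(Br)c(C)c1OC | intermediate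
9 | 5-bromo-2,3-dimethoxy-4-methylbenzaldehyde | COc1c(C=O)cc(Br)c(C)c1OC | intermediate
10 | 5-bromo-2,3-dimethoxy-4-methylphenyl formate | COc1c(OC=O)cc(Br)c(C)c1OC | intermediate
11 | 5-bromo-2,3-dimethoxy-4-methylphenol | COc1c(O)cc(Br)c(C)c1OC | intermediate
12 | 1-[3-(benzyloxy)-5'-hydroxy-3',4',5-trimethoxy-2'-methylbiphenyl-2-yl]ethan-1-one | COc1cc(OCc2ccccc2)c(C(C)=O)c(c1)-c1cc(O)c(OC)c(OC)c1C | intermediate
13 | (aR)-1-[3-(benzyloxy)-2'-bromo-3'-hydroxy-4',5,5'-trimethoxy-6'-methylbiphenyl-2-yl]ethan-1-one | COc1cc(OCc2ccccc2)c(C(C)=O)c(c1)-c1c(Br)c(O)c(OC)c(OC)c1C | intermediate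
14 | (4R)-3-[2-acetyl-3-(benzyloxy)-5-methoxyphenyl]-2-bromo-4-hydroperoxy-5,6-dimethoxy-4-methylcyclohexa-2,5-dien-1-one (axis aR) | COC1=C(OC)[C@](C)(OO)C(c2cc(OC)cc(OCc3ccccc3)c2C(C)=O)=C(Br)C1=O | intermediate
15 | (4R)-3-[2-acetyl-3-(benzyloxy)-5-methoxyphenyl]-2-bromo-4-hydroxy-5,6-dimethoxy-4-methylcyclohexa-2,5-dien-1-one (axis aR) | COC1=C(OC)[C@](C)(O)C(c2cc(OC)cc(OCc3ccccc3)c2C(C)=O)=C(Br)C1=O | intermediate
16 | 4,4-diethoxybutan-1-amine | CCOC(CCCN)OCC | starting material
17 | (4R)-3-[2-acetyl-3-(benzyloxy)-5-methoxyphenyl]-2-bromo-5-[(4,4-diethoxybutyl)amino]-4-hydroxy-6-methoxy-4-methylcyclohexa-2,5-dien-1-one (axis aR) | COC1=C(NCCCC(OCC)OCC)[C@](C)(O)C(c2cc(OC)cc(OCc3ccccc3)c2C(C)=O)=C(Br)C1=O | intermediate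
18 | C8a-bromo dienone aminal, 5R, aminal carbon S, aminal H cis to C5–CH3, 2-acetyl-3-(benzyloxy)-5-methoxyphenyl at C4b (axis aR) | COC1=C2N3CCC[C@@H]3O[C@]2(C)C(=C(Br)C1=O)c1cc(OC)cc(OCc2ccccc2)c1C(C)=O | intermediate
19 | C1 O-benzyl ether of the target, 5R, aminal carbon S | COC1=C2N3CCC[C@@H]3O[C@]2(C)C2=C(CC(=O)c3c(OCc4ccccc4)cc(OC)cc32)C1=O | intermediate
20 | CNP0528850.1, 5R, aminal carbon S | COC1=C2N3CCC[C@@H]3O[C@]2(C)C2=C(CC(=O)c3c(O)cc(OC)cc32)C1=O | target

Total step count: 14. Longest linear sequence: 11 steps (steps 1–4 and 8–14, from 1).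

Steps most likely to fail

Step 13. After oxidative addition, enolate formation on palladium may be slow. Hydrodebromination, O-vinylation or base-induced 5-exo conjugate addition of the enolate to C4b could then take over. The fallback sets out from 18 and removes the Brønsted base from the coupling. Soft enolisation with TMSOTf and Et3N in CH2Cl2 at 0 °C should give the trimethylsilyl enol ether F1. F1 is then heated with Bu3SnF and PdCl2[P(o-tolyl)3]2 in toluene at 100 °C. The tin enolate formed in situ transmetalates to the vinylpalladium bromide under neutral conditions and the same C8a–C9 bond forms. The route is rejoined at 19.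

Step 9. Uncatalysed background bromination of the very electron-rich phenol, or loose binding of the ketone to the urea, would erode the enantiomeric purity of the axis. The fallback sets out from 12 and replaces catalysis by classical resolution with recycling. NBS in MeCN gives the racemic bromobiaryl phenol F2. Acylation of the C8 phenol with (−)-menthyl chloroformate (Et3N, DMAP, CH2Cl2) gives two diastereomeric carbonates, which are separated by crystallisation or chromatography. These are the aR menthyl carbonate F3 and its aS diastereomer F4. K2CO3 in MeOH releases the phenol from F3 and rejoins the route at 13. F4 is heated in refluxing mesitylene to re-equilibrate the axis and is then resubmitted to the separation.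

Step 11. Attack at C6 is slowed by the neighbouring quaternary C5 and by the donor at C7. The exchange may therefore stall, or need temperatures at which the quinol degrades. The fallback sets out from 15 and 16 and reverses the order of bond formation, so that the C6–N bond forms intramolecularly. Compound 16 is hydrolysed with 2 M HCl and basified with K2CO3 to give 1-pyrroline F5, which is used as its equilibrating monomer/trimer solution. With 15 and catalytic CF3CO2H in CH2Cl2, the C5 hydroxyl should add to the C=N bond. The resulting N–H then attacks C6 in a 5-exo closure with loss of methanol, and the acid equilibrates the aminal carbon. The route is rejoined at 18, bypassing 17.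

Further compounds
F1 | step 13 | trimethylsilyl enol ether of 18 | COC1=C2N3CCC[C@@H]3O[C@]2(C)C(=C(Br)C1=O)c1cc(OC)cc(OCc2ccccc2)c1C(=C)O[Si](C)(C)C
F2 | step 9 | racemic bromobiaryl phenol (both axis senses of 13) | COc1cc(OCc2ccccc2)c(C(C)=O)c(c1)-c1c(Br)c(O)c(OC)c(OC)c1C
F3 | step 9 | aR (1R,2S,5R)-menthyl carbonate of 13 | C[C@@H]1CC[C@H]([C@@H](C1)OC(=O)Oc1c(Br)c(-c2cc(OC)cc(OCc3ccccc3)c2C(C)=O)c(C)c(OC)c1OC)C(C)C
F4 | step 9 | aS (1R,2S,5R)-menthyl carbonate, axis diastereomer of F3 | C[C@@H]1CC[C@H]([C@@H](C1)OC(=O)Oc1c(Br)c(-c2cc(OC)cc(OCc3ccccc3)c2C(C)=O)c(C)c(OC)c1OC)C(C)C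
F5 | step 11 | 1-pyrroline (3,4-dihydro-2H-pyrrole) | C1CC=NC1
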